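## The problem

The target is a 5-deoxy proanthocyanidin dimer. An upper flavan-3-ol (benzo ring A, pyran ring C, catechol ring B; atoms O1, C2, C3, C4, C4a, C5–C8, C8a) is bonded through its benzylic C4 to C6' of a lower flavan-3,4-diol (rings D, F, E; primed atoms). The central bond therefore joins a stereocentre to an arene carbon that sits next to the C7' oxygen. There are six stereocentres in two triads: upper (2R,3S,4R), all-trans, and lower (2R,3S,4S), 2,3-trans-3,4-cis. Within a triad the C2 aryl group can send a reagent to the opposite face of a C3=C4 alkene and so control C3 and C4. The two triads are separated by the freely rotating C4–C6' bond and cannot control each other, so each C2 needs its own source of absolute configuration. The lower C4' carbinol is benzylic to ring D and activated by O1' (ortho) and O7' (para). Acid ionises it, with epimerisation or self-condensation, and hydrogen on palladium can cleave it, so the last steps must be neutral. The six phenols and three aliphatic hydroxyls make the free compound polar and easily oxidised, which calls for one global phenol protecting group removed last. The feature that opens the structure is upper C4: it carries ring A (through C4a), ring D (through C6') and one hydrogen cis to the C3 hydroxyl. This is the pattern left by anti-Markovnikov syn hydration of a C3=C4 alkene, and the matching 1,1-diarylethene is nucleophilic enough to close C2–C3 onto an oxocarbenium ion held on O1.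

## Retrosynthesis

**24 to 23 to 22 (O–benzyl and O–silicon bonds).** All six phenols are carried as benzyl ethers from the two starting materials, so one hydrogenolysis of triol 23 ends the synthesis. The lower cis-diol is carried as two tert-butyldimethylsilyl ethers (22), not as an acetonide. Hydrolysing an acetal at the end would need acid at the very C4'–O bond that ionises most easily, whereas fluoride attacks silicon and leaves the C–O bond alone. The forward steps must not reduce or epimerise C4'.

**22 to 20 (C3–O and C4–H).** Removing the C3 hydroxyl and the C4 hydrogen gives the 4-aryl-flav-3-ene 20. The neighbouring cut, the C4–C6' bond through a flavan-4-yl cation, would have to choose between C6' and C8' and would expose the lower carbinol to the same acid. The hydroboration cut removes two stereocentres at once and makes both depend on C2. It asks that borane place boron on C3 from the face opposite the C2 aryl group.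

**20 to 19 (C2–C3, ring C; key disconnection).** Opening ring C between C2 and C3 leaves O1–C2 as part of an acetal and C3/C4 as a 1,1-diarylethene. The alternatives are closure at O1–C2 (a phenol onto a 1,3-diarylallyl cation) or at C4–C4a (Friedel–Crafts). The C2–C3 cut alone turns the precursor into three simple pieces joined at oxygen and at the vinyl carbon, and leaves no upper stereocentre in 19. The forward reaction must control the face of the oxocarbenium ion at C2.

**19 to 17 and 3 (acetal C–O bond).** The acetal is chosen as O-aryl O-pivaloyl, not O-aryl O-methyl. A benzaldehyde aryl methyl acetal ionises preferentially by loss of the phenol, which would untether the alkene. An acyloxy acetal can only lose the carboxylic acid, which leaves the cation on the aryl oxygen. The acetal 19 is cut to phenol 17 and aldehyde 3, joined through the chloro ester 18 under basic conditions.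

**17 to 16 to 11 and 12 (allyl–O, then the vinyl C–C6' bond).** The free phenol is masked as an allyl ether (16), which comes off under neutral conditions. The diarylethene is cut at the bond to ring D into aryl bromide 11 (as aryllithium 13 and organocerium 14) and methyl ketone 12, with carbinol 15 dehydrated in the same operation. This cut forms the interflavan bond of the target from an aryl nucleophile whose position is fixed by the bromine, so no C6'/C8' question arises.

**11 to 10 to 9 to 8 (C–Br, O–Si, both C–O bonds of the diol).** Bromination of 10 at the carbon para to O1' and ortho to the benzyloxy group is the innate selectivity of the ring. Diol 9 is the cis-dihydroxylation product of flav-3-ene 8 on the face opposite the C2 aryl group, which gives the 2,3-trans-3,4-cis pattern of the lower unit directly.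

**8 to 6 to 5 (dehydration; source of absolute configuration).** Flavene 8 comes from cis-flavan-4-ol 6 by elimination. Alcohol 6 comes from racemic flavanone 5 by kinetic resolution in an asymmetric transfer hydrogenation. This is well precedented for flavanones and delivers the alcohol needed for the elimination.

**5 to 4 to 2 and 3; 2 to 1; 12 to 2.** Flavanone 5 is the oxa-Michael isomer of chalcone 4, the aldol condensation product of ketone 2 and aldehyde 3. Ketone 2 is the mono-benzyl ether of 1, and 12 is its allyl ether. Both halves of the target thus come from 1 and 3.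

## Roads not taken

**Alternative 1:** The cut is the C4'–C4a' bond of ring F in the lower unit. The iodo aldehyde A2 (iodine on C4a', side chain O1'–C2'–C3'–CHO) would be treated with CrCl2 and catalytic NiCl2. The arylchromium species would add to the tethered α-benzyloxy aldehyde and give the octa-O-benzyl dimer A1 with ring F closed and the C4' hydroxyl free.
- Merits: the sensitive carbinol is made late under neutral conditions and never needs a protecting group, so one hydrogenolysis finishes the synthesis. In end-game economy this road is better than the chosen one (one step from A1 against two from 22).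
- Weak points: A2 must already contain the complete upper triad and the C4–C6' bond, for which this strategy offers nothing. The acyclic C2' aryl ether must be built with stereocontrol beside an epimerisable α-alkoxy aldehyde. Aryl halides are the slowest partners in chromium-mediated additions, so reduction of the C–I bond competes. A chair-like closure with the C2' aryl and C3' benzyloxy groups equatorial is expected to place the new hydroxyl equatorial, the 3',4'-trans epimer, unless chelation overrides it.
- Against the better end game, the chosen plan obtains C4' with the correct cis relationship from an early dihydroxylation of a monomer, and its key step builds the upper unit instead of presupposing it.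

**Alternative 2:** The cut is C8a–O1 of ring C, traced back to a carbocycle. Buffered peracid would convert the 3-aryl-6-benzyloxyindan-1-one A4 into the 4-aryl-7-benzyloxy-3,4-dihydrocoumarin A3 by migration of the aryl carbon.
- Merits: C4 is fixed first in a configurationally robust ketone and is untouched by the oxygen insertion. From A3 the other two centres could be relayed from C4 by substrate control (aryl addition to the lactone carbonyl, dehydration, hydroboration anti to the C4 aryl group). That relay needs no asymmetric catalysis at C2, and in this respect it is as good as or better than the chosen plan.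
- Weak points: the migrating aryl carbon is meta to the benzyloxy group and gains nothing from it, so methylene migration competes. The peracid meets a resorcinol diether and two catechol diethers. A4 requires an enantioselective union of the lower-unit arene with the five-membered ring, which only moves the problem of absolute control. Four or five steps still separate A3 from the finished upper unit.
- The chosen plan sets convergence against this (11, 12 and 3 are joined in three steps), uses no oxidant on electron-rich rings, and bounds its stereochemical risk because a wrong C2 epimer would be a separable diastereomer.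

**Alternative 3:** The cut is C4–C4a. Acid would ionise the C4 carbinol of the open-chain aryl ether A6, and ring A would attack through the carbon para to its benzyloxy group to give the hepta-O-benzyl dimer acetonide A5.
- Merits: C2 and C3 can be installed in the acyclic precursor by reliable asymmetric oxidation. The C4 cation is well stabilised by ring D, and closure to the all-equatorial chroman is the expected outcome. No untested asymmetric step is involved, so in certainty of stereocontrol this road is ahead of the chosen one.
- Weak points: the acid must distinguish three similar benzylic C–O bonds. Besides the C4 carbinol there are the C2–O1 aryl ether (ionisation epimerises C2 or expels the aryloxy group) and the acetonide oxygen on C4'. Ring A is only singly activated, so intermolecular attack by richer rings competes. The C2 aryl ether must be made by SN2 displacement at a carbon that prefers SN1. The linear sequence is longer.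
- The chosen plan sets against the better precedent a shorter route, a ring closure under catalytic acid that also creates the alkene for C3 and C4, and a fallback to 20 that needs no new chemistry.

Key step: step 13

Remarks before the steps:
- Abbreviations: Bn is benzyl, TBS is tert-butyldimethylsilyl, Piv is pivaloyl. Ar(L) is the (2R,3R,4S)-7-(benzyloxy)-2-[3,4-bis(benzyloxy)phenyl]-3,4-bis(tert-butyldimethylsilyloxy)chroman-6-yl group of bromide 11.
- Descriptors at some centres change along the route only because protecting groups change the priorities; the geometry does not change.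
- Assumption on the chemistry: the sense of induction stated for the ruthenium catalyst (step 4) follows the closest analogies, and the chiral acid (step 13) is to be the enantiomer that gives (2S)-20. The senses would be confirmed on 6 and 20; the mirror-image catalyst is used if a sense proves opposite.

## Steps

Step 1
Reactants: 1 2,4-dihydroxyacetophenone
Product: 2 4-benzyloxy-2-hydroxyacetophenone
Conditions: BnBr (1.05 equiv), K2CO3, acetone, reflux
Reagents that add atoms: benzyl bromide, BrCc1ccccc1
Why: Williamson etherification; the 2-hydroxyl is held in a hydrogen bond to the carbonyl group, so the 4-hydroxyl is alkylated selectively.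

Step 2
Reactants: 2 4-benzyloxy-2-hydroxyacetophenone; 3 3,4-bis(benzyloxy)benzaldehyde
Product: 4 (E)-1-[4-(benzyloxy)-2-hydroxyphenyl]-3-[3,4-bis(benzyloxy)phenyl]prop-2-en-1-one
Conditions: KOH (aq.), EtOH, rt
Reagents that add atoms: none
Why: Claisen–Schmidt condensation; loss of water by E1cB gives the E enone, and the 2'-phenoxide keeps the chalcone open in strong base.

Step 3
Reactants: 4 (E)-chalcone
Product: 5 rac-7-(benzyloxy)-2-[3,4-bis(benzyloxy)phenyl]chroman-4-one
Conditions: NaOAc, EtOH, reflux
Reagents that add atoms: none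
Why: Intramolecular oxa-Michael addition under weak base, the standard chalcone to flavanone isomerisation; the equilibrium favours the flavanone when the chalcone has no 6'-substituent, and unchanged 4 is recycled.

Step 4
Reactants: 5 racemic flavanone
Product: 6 (2S,4S)-7-(benzyloxy)-2-[3,4-bis(benzyloxy)phenyl]chroman-4-ol (2,4-cis)
Conditions: RuCl(p-cymene)[(S,S)-TsDPEN] (1 mol %), HCO2H/Et3N (5:2), EtOAc, rt, stopped near half conversion
Reagents that add atoms: none
Why: Kinetic resolution by Noyori-type asymmetric transfer hydrogenation, a known route to enantioenriched cis-flavan-4-ols; the catalyst sets C4 as (S) and reduces only the enantiomer that can accept hydride anti to the C2 aryl group, which fixes C2 as (S); the unreacted (R) enantiomer of 5 is separated, racemised through 4 under the conditions of step 3 and resubmitted.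

Step 5
Reactants: 6 (2S,4S)-flavan-4-ol
Product: 8 (S)-7-(benzyloxy)-2-[3,4-bis(benzyloxy)phenyl]-2H-chromene, via C4 mesylate 7 (not isolated)
Conditions: MsCl, Et3N, CH2Cl2, 0 °C to rt
Reagents that add atoms: none
Why: Mesylation and E1-type elimination; the sulfonate on a carbon activated by O1 and O7 ionises readily and triethylamine removes a C3 proton, and the basic medium leaves the C2 stereocentre untouched.

Step 6
Reactants: 8 (S)-flav-3-ene
Product: 9 (2R,3S,4S)-7-(benzyloxy)-2-[3,4-bis(benzyloxy)phenyl]chroman-3,4-diol (2,3-trans-3,4-cis)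
Conditions: OsO4 (2 mol %), NMO, acetone/H2O, rt
Reagents that add atoms: N-methylmorpholine N-oxide, C[N+]1([O-])CCOCC1; water, O (both oxygen atoms pass through catalytic osmium tetroxide, O=[Os](=O)(=O)=O)
Why: Upjohn syn-dihydroxylation; osmium tetroxide adds to the face opposite the C2 aryl group, as known for flav-3-enes, so C3 and C4 are set cis to each other and trans to the aryl group; recrystallisation of 9 is the point at which enantiomeric purity would be raised.

Step 7
Reactants: 9 diol
Product: 10 (2R,3R,4S)-7-(benzyloxy)-2-[3,4-bis(benzyloxy)phenyl]-3,4-bis(tert-butyldimethylsilyloxy)chroman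
Conditions: TBSOTf, 2,6-lutidine, CH2Cl2, 0 °C to rt
Reagents that add atoms: tert-butyldimethylsilyl triflate, CC(C)(C)[Si](C)(C)OS(=O)(=O)C(F)(F)F
Why: Silylation of both secondary hydroxyls with a silyl triflate; the silyl ethers tolerate aryllithium, catalytic strong acid at low temperature, borane and alkaline peroxide, and are later removed by fluoride without acid at C4.

Step 8
Reactants: 10 bis-silyl ether
Product: 11 (2R,3R,4S)-7-(benzyloxy)-2-[3,4-bis(benzyloxy)phenyl]-6-bromo-3,4-bis(tert-butyldimethylsilyloxy)chroman, Ar(L)–Br
Conditions: NBS, CH2Cl2, −20 °C, dark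
Reagents that add atoms: N-bromosuccinimide, O=C1CCC(=O)N1Br
Why: Electrophilic aromatic bromination; C6 is para to O1 and ortho to the benzyloxy group and is the most activated open position (C8 lies between two oxygens and the catechol-type ring is less activated), as known for benzylated flavans.

Step 9
Reactants: 2 4-benzyloxy-2-hydroxyacetophenone
Product: 12 1-[2-(allyloxy)-4-(benzyloxy)phenyl]ethanone
Conditions: allyl bromide, K2CO3, DMF, 50 °C
Reagents that add atoms: allyl bromide, C=CCBr
Why: Williamson etherification of the chelated phenol in a dipolar aprotic solvent; allyl survives the organometallic step and mild acid and is later removed under neutral conditions.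

Step 10
Reactants: 11 Ar(L)–Br; 12 1-[2-(allyloxy)-4-(benzyloxy)phenyl]ethanone
Product: 16 1-[2-(allyloxy)-4-(benzyloxy)phenyl]-1-Ar(L)-ethene, via aryllithium 13 (not isolated), via arylcerium dichloride 14 (not isolated), via tertiary carbinol 15 (not isolated)
Conditions: n-BuLi, THF, −78 °C; CeCl3, −78 °C; 12, −78 to −40 °C; aq. NH4Cl; crude carbinol, PPTS (cat.), 4 Å MS, toluene, 50 °C
Reagents that add atoms: none
Why: Bromine–lithium exchange, transmetalation to the organocerium reagent (Imamoto conditions, which suppress enolisation of the methyl ketone), 1,2-addition, then acid-catalysed E1 dehydration of the doubly benzylic tertiary alcohol, which can only lose a methyl proton; this forms the C4–C6' bond of the target at the position fixed by the bromine.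

Step 11
Reactants: 16 allyl-protected 1,1-diarylethene
Product: 17 5-(benzyloxy)-2-[1-Ar(L)-vinyl]phenol
Conditions: Pd(PPh3)4 (cat.), morpholine, THF, rt
Reagents that add atoms: none
Why: Tsuji–Trost deallylation; the π-allyl palladium complex passes the allyl group to morpholine under neutral conditions that spare the acid-sensitive diarylethene, the benzyl ethers and the silyl ethers.

Step 12
Reactants: 17 5-(benzyloxy)-2-[1-Ar(L)-vinyl]phenol; 3 3,4-bis(benzyloxy)benzaldehyde
Product: 19 [3,4-bis(benzyloxy)phenyl]{5-(benzyloxy)-2-[1-Ar(L)-vinyl]phenoxy}methyl pivalate (both epimers at the acetal carbon), via alpha-chlorobenzyl pivalate 18 (not isolated)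
Conditions: 3, PivCl, ZnCl2 (cat.), CH2Cl2, 0 °C to rt; solution added to 17, NaH, THF/DMF, −20 to 0 °C
Reagents that add atoms: pivaloyl chloride, CC(C)(C)C(=O)Cl
Why: Lewis acid-catalysed addition of an acyl chloride to an aldehyde gives the 1-chloroalkyl ester, which O-alkylates the sodium phenoxide in a Williamson reaction of SN1 character, as chloromethyl pivalate does with phenols; the basic medium protects the diarylethene, the bulky pivalate resists acyl transfer, and the stereorandom acetal carbon is of no consequence because it is ionised next.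

Step 13
Reactants: 19 O-aryl O-pivaloyl acetal
Product: 20 (2S)-7-(benzyloxy)-2-[3,4-bis(benzyloxy)phenyl]-4-Ar(L)-2H-chromene
Conditions: chiral imidodiphosphorimidate Brønsted acid (BINOL-derived, N-triflyl, 3,3'-diaryl; 5 mol %), CHCl3, −40 °C
Reagents that add atoms: none
Why: Proposed new method: the strong chiral acid protonates the pivalate carbonyl of 19 and pivalic acid leaves, the only ionisation open to an O-aryl O-acyl acetal, which gives an O-aryl oxocarbenium ion at C2 (also stabilised by ring B) paired with the confined imidodiphosphorimidate anion; both acetal epimers converge on this planar ion. The CH2 terminus of the tethered 1,1-diarylethene attacks C2 in a 6-endo-trig closure that forms C2–C3 and ring C, and the resulting C4 cation, stabilised by ring A and by O7' and O1' of ring D, gives up a C3 proton to the anion, which forms the conjugated C3=C4 alkene and returns the acid. The closest known reactions are the acid-mediated Prins-type condensations of 2-(1-arylvinyl)phenols with aldehyde equivalents to 2,4-disubstituted 2H-chromenes and the imidodiphosphorimidate-catalysed asymmetric Prins cyclisations of homoallylic alcohols with aldehydes; face control of an O-aryl oxocarbenium ion in a chromene closure has not been shown. The new C2 stereocentre is set by the chiral counter-anion (catalyst control), because the stereocentres of the lower unit lie beyond a freely rotating aryl–vinyl bond and cannot bias the face. The step needs face selectivity at C2, endo regiochemistry and one sense of ionisation: the catalyst supplies the first, the diaryl-stabilised C4 cation the second and the pivalate leaving group the third. Because 19 is a single enantiomer in its lower half, the C2 epimer of 20 would be a diastereomer and should be removable by chromatography.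

Step 14
Reactants: 20 4-aryl-flav-3-ene
Product: 22 (2R,3S,4S)-7-(benzyloxy)-2-[3,4-bis(benzyloxy)phenyl]-4-Ar(L)-chroman-3-ol (2,3-trans-3,4-trans), via C3 alkylborane 21 (not isolated)
Conditions: BH3·THF, THF, 0 °C to rt; then NaOH, H2O2, 0 °C
Reagents that add atoms: hydrogen peroxide, OO
Why: Brown hydroboration–oxidation, known to turn flav-3-enes into 2,3-trans-flavan-3-ols; boron adds to C3 (less substituted, with C4 better able to carry positive charge) and hydrogen to C4 in a syn addition on the face opposite the C2 aryl group, and oxidation with retention leaves the C3 hydroxyl trans to both aryl groups.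

Step 15
Reactants: 22 bis-silyl ether
Product: 23 (2R,3S,4S)-7-(benzyloxy)-2-[3,4-bis(benzyloxy)phenyl]-6-[(2R,3S,4S)-7-(benzyloxy)-2-[3,4-bis(benzyloxy)phenyl]-3-hydroxychroman-4-yl]chroman-3,4-diol
Conditions: TBAF, AcOH, THF, rt
Reagents that add atoms: none
Why: Fluoride-mediated desilylation buffered with acetic acid; the Si–O bonds are cleaved and the C–O bonds are not, so the benzylic C4' configuration is kept.

Step 16
Reactants: 23 hexa-O-benzyl triol
Product: 24 (2R,3S,4S)-2-(3,4-dihydroxyphenyl)-6-[(2R,3S,4R)-2-(3,4-dihydroxyphenyl)-3,7-dihydroxychroman-4-yl]chroman-3,4,7-triol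
Conditions: H2 (1 atm), Pd(OH)2/C, THF/MeOH, rt
Reagents that add atoms: none
Why: Catalytic hydrogenolysis of six aryl benzyl ethers, which are cleaved far faster than a free secondary benzylic alcohol under neutral conditions; filtration and evaporation give the polyphenol without acid or base.

## Compound list

1 | 2,4-dihydroxyacetophenone | CC(=O)c1ccc(O)cc1O | starting material
2 | 4-benzyloxy-2-hydroxyacetophenone | CC(=O)c1ccc(OCc2ccccc2)cc1O | intermediate
3 | 3,4-bis(benzyloxy)benzaldehyde | O=Cc1ccc(OCc2ccccc2)c(OCc2ccccc2)c1 | starting material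
4 | (E)-1-[4-(benzyloxy)-2-hydroxyphenyl]-3-[3,4-bis(benzyloxy)phenyl]prop-2-en-1-one | O=C(/C=C/c1ccc(OCc2ccccc2)c(OCc2ccccc2)c1)c1ccc(OCc2ccccc2)cc1O | intermediate
5 | rac-7-(benzyloxy)-2-[3,4-bis(benzyloxy)phenyl]chroman-4-one | O=C1CC(c2ccc(OCc3ccccc3)c(OCc3ccccc3)c2)Oc2cc(OCc3ccccc3)ccc12 | intermediate
6 | (2S,4S)-7-(benzyloxy)-2-[3,4-bis(benzyloxy)phenyl]chroman-4-ol | c1ccccc1COc1ccc2c(c1)O[C@H](c1ccc(OCc3ccccc3)c(OCc3ccccc3)c1)C[C@@H]2O | intermediate
7 | 4-O-methanesulfonate of 6 | c1ccccc1COc1ccc2c(c1)O[C@H](c1ccc(OCc3ccccc3)c(OCc3ccccc3)c1)C[C@@H]2OS(C)(=O)=O | intermediate (not isolated)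
8 | (S)-7-(benzyloxy)-2-[3,4-bis(benzyloxy)phenyl]-2H-chromene | c1ccccc1COc1ccc2c(c1)O[C@H](c1ccc(OCc3ccccc3)c(OCc3ccccc3)c1)C=C2 | intermediate
9 | (2R,3S,4S)-7-(benzyloxy)-2-[3,4-bis(benzyloxy)phenyl]chroman-3,4-diol | c1ccccc1COc1ccc2c(c1)O[C@H](c1ccc(OCc3ccccc3)c(OCc3ccccc3)c1)[C@@H](O)[C@H]2O | intermediate
10 | (2R,3R,4S)-7-(benzyloxy)-2-[3,4-bis(benzyloxy)phenyl]-3,4-bis(tert-butyldimethylsilyloxy)chroman | c1ccccc1COc1ccc2c(c1)O[C@H](c1ccc(OCc3ccccc3)c(OCc3ccccc3)c1)[C@@H](O[Si](C)(C)C(C)(C)C)[C@H]2O[Si](C)(C)C(C)(C)C | intermediate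
11 | (2R,3R,4S)-7-(benzyloxy)-2-[3,4-bis(benzyloxy)phenyl]-6-bromo-3,4-bis(tert-butyldimethylsilyloxy)chroman, Ar(L)–Br | Brc1cc2c(cc1OCc3ccccc3)O[C@H](c3ccc(OCc4ccccc4)c(OCc4ccccc4)c3)[C@@H](O[Si](C)(C)C(C)(C)C)[C@H]2O[Si](C)(C)C(C)(C)C | intermediate
12 | 1-[2-(allyloxy)-4-(benzyloxy)phenyl]ethanone | CC(=O)c1ccc(OCc2ccccc2)cc1OCC=C | intermediate
13 | 6-lithio derivative of 10, Ar(L)–Li | [Li]c1cc2c(cc1OCc3ccccc3)O[C@H](c3ccc(OCc4ccccc4)c(OCc4ccccc4)c3)[C@@H](O[Si](C)(C)C(C)(C)C)[C@H]2O[Si](C)(C)C(C)(C)C | intermediate (not isolated)
14 | 6-(dichlorocerio) derivative of 10, Ar(L)–CeCl2 | Cl[Ce](Cl)c1cc2c(cc1OCc3ccccc3)O[C@H](c3ccc(OCc4ccccc4)c(OCc4ccccc4)c3)[C@@H](O[Si](C)(C)C(C)(C)C)[C@H]2O[Si](C)(C)C(C)(C)C | intermediate (not isolated)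
15 | 1-[2-(allyloxy)-4-(benzyloxy)phenyl]-1-Ar(L)-ethanol (both carbinol epimers) | CC(O)(c1ccc(OCc2ccccc2)cc1OCC=C)c1cc2c(cc1OCc3ccccc3)O[C@H](c3ccc(OCc4ccccc4)c(OCc4ccccc4)c3)[C@@H](O[Si](C)(C)C(C)(C)C)[C@H]2O[Si](C)(C)C(C)(C)C | intermediate (not isolated)
16 | 1-[2-(allyloxy)-4-(benzyloxy)phenyl]-1-Ar(L)-ethene | C=C(c1ccc(OCc2ccccc2)cc1OCC=C)c1cc2c(cc1OCc3ccccc3)O[C@H](c3ccc(OCc4ccccc4)c(OCc4ccccc4)c3)[C@@H](O[Si](C)(C)C(C)(C)C)[C@H]2O[Si](C)(C)C(C)(C)C | intermediate
17 | 5-(benzyloxy)-2-[1-Ar(L)-vinyl]phenol | C=C(c1ccc(OCc2ccccc2)cc1O)c1cc2c(cc1OCc3ccccc3)O[C@H](c3ccc(OCc4ccccc4)c(OCc4ccccc4)c3)[C@@H](O[Si](C)(C)C(C)(C)C)[C@H]2O[Si](C)(C)C(C)(C)C | intermediate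
18 | [3,4-bis(benzyloxy)phenyl](chloro)methyl pivalate (racemic) | CC(C)(C)C(=O)OC(Cl)c1ccc(OCc2ccccc2)c(OCc2ccccc2)c1 | intermediate (not isolated)
19 | [3,4-bis(benzyloxy)phenyl]{5-(benzyloxy)-2-[1-Ar(L)-vinyl]phenoxy}methyl pivalate (both epimers at the acetal carbon) | CC(C)(C)C(=O)OC(c1ccc(OCc2ccccc2)c(OCc2ccccc2)c1)Oc1cc(OCc2ccccc2)ccc1C(=C)c1cc2c(cc1OCc3ccccc3)O[C@H](c3ccc(OCc4ccccc4)c(OCc4ccccc4)c3)[C@@H](O[Si](C)(C)C(C)(C)C)[C@H]2O[Si](C)(C)C(C)(C)C | intermediate
20 | (2S)-7-(benzyloxy)-2-[3,4-bis(benzyloxy)phenyl]-4-Ar(L)-2H-chromene | c1ccccc1COc1ccc2c(c1)O[C@H](c1ccc(OCc3ccccc3)c(OCc3ccccc3)c1)C=C2c1cc2c(cc1OCc3ccccc3)O[C@H](c3ccc(OCc4ccccc4)c(OCc4ccccc4)c3)[C@@H](O[Si](C)(C)C(C)(C)C)[C@H]2O[Si](C)(C)C(C)(C)C | intermediate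
21 | C3 dihydridoboryl adduct of 20 (boron on C3 and hydrogen on C4, both anti to the C2 aryl group) | c1ccccc1COc1ccc2c(c1)O[C@H](c1ccc(OCc3ccccc3)c(OCc3ccccc3)c1)[C@@H](B)[C@@H]2c1cc2c(cc1OCc3ccccc3)O[C@H](c3ccc(OCc4ccccc4)c(OCc4ccccc4)c3)[C@@H](O[Si](C)(C)C(C)(C)C)[C@H]2O[Si](C)(C)C(C)(C)C | intermediate (not isolated)
22 | (2R,3S,4S)-7-(benzyloxy)-2-[3,4-bis(benzyloxy)phenyl]-4-Ar(L)-chroman-3-ol | c1ccccc1COc1ccc2c(c1)O[C@H](c1ccc(OCc3ccccc3)c(OCc3ccccc3)c1)[C@@H](O)[C@@H]2c1cc2c(cc1OCc3ccccc3)O[C@H](c3ccc(OCc4ccccc4)c(OCc4ccccc4)c3)[C@@H](O[Si](C)(C)C(C)(C)C)[C@H]2O[Si](C)(C)C(C)(C)C | intermediate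
23 | (2R,3S,4S)-7-(benzyloxy)-2-[3,4-bis(benzyloxy)phenyl]-6-[(2R,3S,4S)-7-(benzyloxy)-2-[3,4-bis(benzyloxy)phenyl]-3-hydroxychroman-4-yl]chroman-3,4-diol | c1ccccc1COc1ccc2c(c1)O[C@H](c1ccc(OCc3ccccc3)c(OCc3ccccc3)c1)[C@@H](O)[C@@H]2c1cc2c(cc1OCc3ccccc3)O[C@H](c3ccc(OCc4ccccc4)c(OCc4ccccc4)c3)[C@@H](O)[C@H]2O | intermediate
24 | (2R,3S,4S)-2-(3,4-dihydroxyphenyl)-6-[(2R,3S,4R)-2-(3,4-dihydroxyphenyl)-3,7-dihydroxychroman-4-yl]chroman-3,4,7-triol | Oc1ccc2c(c1)O[C@H](c1ccc(O)c(O)c1)[C@@H](O)[C@@H]2c1cc2c(cc1O)O[C@H](c1ccc(O)c(O)c1)[C@@H](O)[C@H]2O | target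

## Step count and least certain steps

Total step count: 16. Longest linear sequence: 15 steps (steps 1–8 and 10–16, from 1 to 24); step 9 is a one-step branch from 2.

**Step 13 (key step, the one step beyond known chemistry).** The most likely failure is poor face selectivity at C2, because the chiral anion must discriminate the faces of a flat, strongly stabilised O-aryl oxocarbenium ion with no help from the substrate. Two further risks are acid-induced oligomerisation of the diarylethene through protonation at its CH2 terminus, and erosion of C2 in the product by reversible ionisation of the C2–O1 bond to a 1,3-diarylallyl cation. The fallback uses known chemistry and takes C2 from the resolved series. It sets out from 6 and 11 and returns at 20. Alcohol 6 is oxidised with MnO2 to (S)-7-(benzyloxy)-2-[3,4-bis(benzyloxy)phenyl]chroman-4-one F1. Bromide 11 is converted into 13 and 14 as in step 10 and added to F1 (the organocerium reagent limits enolisation and ring opening of the flavanone). The resulting tertiary 4-Ar(L)-flavan-4-ol F2 is dehydrated with catalytic PPTS to 20.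

**Step 12.** The likely failures are self-condensation of the electron-rich chloro ester under ZnCl2 before it meets the phenoxide, C-alkylation or acyl transfer in place of O-alkylation, and hydrolytic loss of the labile acetal during isolation. The fallback sets out from 17 and 3 and returns at 20. Aldehyde 3 is converted with trimethyl orthoformate and catalytic TsOH in MeOH into 3,4-bis(benzyloxy)benzaldehyde dimethyl acetal F3. Acetyl chloride turns F3 into [3,4-bis(benzyloxy)phenyl](chloro)methyl methyl ether F4, which alkylates the sodium salt of 17 to the O-aryl O-methyl acetal F5. The acid of step 13, with 5 Å sieves to take up methanol, then gives 20. In this variant the phenol may leave first; the fragments would then recombine by attack of the alkene on the methyl oxocarbenium ion and close at O1–C2 afterwards, to the same flavene.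

**Step 14.** The likely failures are slow addition of borane to a trisubstituted alkene crowded by two aryl groups, imperfect face selectivity, and β-elimination of the aryloxy group from the C3 borane with opening of ring C. The fallback sets out from 20 and returns at 22. A copper-catalysed protoboration (CuCl, 1,3-dimesitylimidazolinium chloride, NaOtBu, B2pin2, MeOH, THF) adds boron to C3 and hydrogen to C4 syn and anti to the C2 aryl group. The resulting C3 pinacol boronate F6 is oxidised with NaBO3 in THF/H2O to 22.

**Step 16.** The likely failures are hydrogenolysis of the benzylic C4'–OH bond, which is activated by O1' and O7', and incomplete debenzylation as the polyphenol binds the catalyst. The fallback exchanges the two deprotections; it sets out from 22 and returns at 24. Compound 22 is hydrogenolysed over Pd(OH)2/C while the C4' oxygen is shielded as a bulky silyl ether, which gives the hexaphenol bis-silyl ether F7. F7 is then desilylated with Et3N·3HF in THF/MeCN to 24.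

**Step 10.** The likely failures are enolisation of ketone 12 in place of addition, proton transfer from the ortho benzyloxy CH2 to the aryllithium before it reacts, and acid-induced dimerisation of the diarylethene during dehydration. The fallback sets out from 11 and returns at 15 and then 16. Aryllithium 13 is added to the non-enolisable 2-(allyloxy)-4-(benzyloxy)benzaldehyde F8 (made from 2,4-dihydroxybenzaldehyde as 12 is made from 1). The diarylmethanol F9 is oxidised with MnO2 to the benzophenone F10. MeMgBr then adds to F10 to give 15, which is dehydrated as before.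

## Further compounds

F1 | step 13 | (S)-7-(benzyloxy)-2-[3,4-bis(benzyloxy)phenyl]chroman-4-one | c1ccccc1COc1ccc2c(c1)O[C@H](c1ccc(OCc3ccccc3)c(OCc3ccccc3)c1)CC2=O
F2 | step 13 | (2S)-7-(benzyloxy)-2-[3,4-bis(benzyloxy)phenyl]-4-Ar(L)-chroman-4-ol (C4 epimers) | c1ccccc1COc1ccc2c(c1)O[C@H](c1ccc(OCc3ccccc3)c(OCc3ccccc3)c1)CC2(O)c1cc2c(cc1OCc3ccccc3)O[C@H](c3ccc(OCc4ccccc4)c(OCc4ccccc4)c3)[C@@H](O[Si](C)(C)C(C)(C)C)[C@H]2O[Si](C)(C)C(C)(C)C
F3 | step 12 | 3,4-bis(benzyloxy)benzaldehyde dimethyl acetal | COC(OC)c1ccc(OCc2ccccc2)c(OCc2ccccc2)c1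
F4 | step 12 | [3,4-bis(benzyloxy)phenyl](chloro)methyl methyl ether (racemic) | COC(Cl)c1ccc(OCc2ccccc2)c(OCc2ccccc2)c1
F5 | step 12 | 1,2-bis(benzyloxy)-4-[{5-(benzyloxy)-2-[1-Ar(L)-vinyl]phenoxy}(methoxy)methyl]benzene (both acetal epimers) | COC(c1ccc(OCc2ccccc2)c(OCc2ccccc2)c1)Oc1cc(OCc2ccccc2)ccc1C(=C)c1cc2c(cc1OCc3ccccc3)O[C@H](c3ccc(OCc4ccccc4)c(OCc4ccccc4)c3)[C@@H](O[Si](C)(C)C(C)(C)C)[C@H]2O[Si](C)(C)C(C)(C)C
F6 | step 14 | C3 pinacol boronate of the 2,3-trans-3,4-trans flavan (boron in place of the C3 hydroxyl of 22) | c1ccccc1COc1ccc2c(c1)O[C@H](c1ccc(OCc3ccccc3)c(OCc3ccccc3)c1)[C@@H](B3OC(C)(C)C(C)(C)O3)[C@@H]2c1cc2c(cc1OCc3ccccc3)O[C@H](c3ccc(OCc4ccccc4)c(OCc4ccccc4)c3)[C@@H](O[Si](C)(C)C(C)(C)C)[C@H]2O[Si](C)(C)C(C)(C)C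
F7 | step 16 | 3',4'-bis-O-(tert-butyldimethylsilyl) ether of 24 (all phenols free) | Oc1ccc2c(c1)O[C@H](c1ccc(O)c(O)c1)[C@@H](O)[C@@H]2c1cc2c(cc1O)O[C@H](c1ccc(O)c(O)c1)[C@@H](O[Si](C)(C)C(C)(C)C)[C@H]2O[Si](C)(C)C(C)(C)C
F8 | step 10 | 2-(allyloxy)-4-(benzyloxy)benzaldehyde | O=Cc1ccc(OCc2ccccc2)cc1OCC=C
F9 | step 10 | [2-(allyloxy)-4-(benzyloxy)phenyl]-Ar(L)-methanol (both carbinol epimers) | OC(c1ccc(OCc2ccccc2)cc1OCC=C)c1cc2c(cc1OCc3ccccc3)O[C@H](c3ccc(OCc4ccccc4)c(OCc4ccccc4)c3)[C@@H](O[Si](C)(C)C(C)(C)C)[C@H]2O[Si](C)(C)C(C)(C)C
F10 | step 10 | [2-(allyloxy)-4-(benzyloxy)phenyl]-Ar(L)-methanone | O=C(c1ccc(OCc2ccccc2)cc1OCC=C)c1cc2c(cc1OCc3ccccc3)O[C@H](c3ccc(OCc4ccccc4)c(OCc4ccccc4)c3)[C@@H](O[Si](C)(C)C(C)(C)C)[C@H]2O[Si](C)(C)C(C)(C)C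
A1 | alternative 1 | octa-O-benzyl dimer with free C4' hydroxyl | c3ccccc3COc1ccc2c(c1)O[C@H](c1ccc(OCc3ccccc3)c(OCc3ccccc3)c1)[C@@H](OCc3ccccc3)[C@@H]2c1cc2c(cc1OCc3ccccc3)O[C@H](c1ccc(OCc3ccccc3)c(OCc3ccccc3)c1)[C@@H](OCc3ccccc3)[C@H]2O
A2 | alternative 1 | upper flavan carrying at C4 a 4-iodo-2-benzyloxyphenyl ring whose O1' ether holds the (2R,3R)-2-benzyloxy-3-aryl-3-oxypropanal chain | c3ccccc3COc1ccc2c(c1)O[C@H](c1ccc(OCc3ccccc3)c(OCc3ccccc3)c1)[C@@H](OCc3ccccc3)[C@@H]2c1cc(I)c(cc1OCc3ccccc3)O[C@H](c1ccc(OCc3ccccc3)c(OCc3ccccc3)c1)[C@@H](OCc3ccccc3)C=O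
A3 | alternative 2 | 7-benzyloxy-4-(lower-unit aryl)-3,4-dihydrocoumarin, lower unit as acetonide | c3ccccc3COc1ccc2c(c1)OC(=O)C[C@@H]2c1cc2c(cc1OCc3ccccc3)O[C@H](c1ccc(OCc3ccccc3)c(OCc3ccccc3)c1)[C@@H](OC(C)(C)O4)[C@H]24
A4 | alternative 2 | 6-benzyloxy-3-(lower-unit aryl)indan-1-one, lower unit as acetonide | c3ccccc3COc1ccc2c(c1)C(=O)C[C@@H]2c1cc2c(cc1OCc3ccccc3)O[C@H](c1ccc(OCc3ccccc3)c(OCc3ccccc3)c1)[C@@H](OC(C)(C)O4)[C@H]24
A5 | alternative 3 | hepta-O-benzyl dimer 3',4'-acetonide | c3ccccc3COc1ccc2c(c1)O[C@H](c1ccc(OCc3ccccc3)c(OCc3ccccc3)c1)[C@@H](OCc3ccccc3)[C@@H]2c1cc2c(cc1OCc3ccccc3)O[C@H](c1ccc(OCc3ccccc3)c(OCc3ccccc3)c1)[C@@H](OC(C)(C)O4)[C@H]24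
A6 | alternative 3 | open-chain 3-benzyloxyphenyl ether with C2 aryl, C3 benzyloxy and C4 carbinol on the lower-unit arene (C4 epimers) | c3ccccc3COc1cccc(c1)O[C@H](c1ccc(OCc3ccccc3)c(OCc3ccccc3)c1)[C@@H](OCc3ccccc3)C(O)c1cc2c(cc1OCc3ccccc3)O[C@H](c1ccc(OCc3ccccc3)c(OCc3ccccc3)c1)[C@@H](OC(C)(C)O4)[C@H]24
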